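**Retrosynthetic overview**

- Target ⇐ Mitsunobu ether from umbelliferone and a primary alcohol. The alcohol ⇐ hydroboration of the vinyl group carried from (R)-linalool, which also supplies the side-chain carbinol C3′ and ring carbon C5.
- C1 acetate ⇐ axial alcohol from bulky-hydride reduction of a C1 ketone. C4 carbinol ⇐ equatorial CH3 addition to a C4 ketone. C4 ketone ⇐ Nef reaction of a ring nitro group.
- Key step: the cyclohexane ⇐ nitroalkene + 4-methylpent-1-en-3-one by an amine-catalysed double Michael annulation. C6–C5 forms first and sets C5. C4–C3 then forms by attack of the nitronate (acyl-anion equivalent of the C4 carbonyl) on the enone β-carbon.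
- Nitroalkene ⇐ Henry reaction and dehydration of the aldehyde from selective ozonolysis of O-silyl linalool.
- Ring order: only the cyclohexane is built (step 4); the coumarin is bought intact.

Ring labels used below: C1 (CH–OAc), C2, C3, C4 (C(CH3)OH), C5 (CH bearing the chain), C6 (C(CH3)2); C3′ is the side-chain carbinol.

Assumption: 4-methylpent-1-en-3-one is bought, and the catalyst enantiomer in step 4 is the one that gives the 5S centre in a test run. In the fallback from 7, the (1S,2S) catalyst is taken to give the 3S centre of F1 by analogy with its isobutyraldehyde/nitroalkene additions; if a test run shows the opposite sense, its (1R,2R) mirror image is used.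

**Route**

Step 1
Reactants: 1 (R)-linalool
Product: 2 (3R)-3,7-dimethyl-3-(trimethylsilyloxy)octa-1,6-diene
Conditions: N-(trimethylsilyl)imidazole (1.3 equiv), CH2Cl2, rt
Reagents that add atoms: 1-(trimethylsilyl)imidazole, C[Si](C)(C)n1ccnc1
Why: O-silylation of the tertiary alcohol masks it so that it cannot add (oxa-Michael, five-membered ring) to the nitroalkene made in step 3; the C3′ centre comes unchanged from the chiral pool.

Step 2
Reactants: 2 (3R)-3,7-dimethyl-3-(trimethylsilyloxy)octa-1,6-diene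
Product: 4 (4R)-4-methyl-4-(trimethylsilyloxy)hex-5-enal, via ozonide 3 (not isolated)
Conditions: O3 (1.0 equiv, Sudan Red 7B end point), CH2Cl2, −78 °C; then PPh3, −78 °C → rt
Reagents that add atoms: ozone, [O-][O+]=O
Why: Ozonolysis; the electron-rich trisubstituted alkene reacts far faster than the vinyl group next to the quaternary C–OSi carbon, so one equivalent of ozone cleaves only the isopropylidene end.

Step 3
Reactants: 4 (4R)-4-methyl-4-(trimethylsilyloxy)hex-5-enal
Product: 7 trimethyl{[(3R,6E)-3-methyl-7-nitrohepta-1,6-dien-3-yl]oxy}silane, via nitro alcohol 5 (not isolated), via mesylate 6 (not isolated)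
Conditions: CH3NO2 (10 equiv), 1,1,3,3-tetramethylguanidine (10 mol %), THF, 0 °C; then CH3SO2Cl, Et3N, CH2Cl2, −10 → 0 °C
Reagents that add atoms: nitromethane, C[N+](=O)[O-]
Why: Henry reaction followed by mesylation and E1cB elimination gives the E-nitroalkene; its nitro carbon is the future C4 carbonyl carbon.

Step 4
Reactants: 7 trimethyl{[(3R,6E)-3-methyl-7-nitrohepta-1,6-dien-3-yl]oxy}silane, 8 4-methylpent-1-en-3-one
Product: 10 (3S,4S)-3-[(3R)-3-hydroxy-3-methylpent-4-en-1-yl]-2,2-dimethyl-4-nitrocyclohexan-1-one, via silyl ether 9 (not isolated)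
Conditions: 8 (2 equiv, slow addition), 1-(trans-2-aminocyclohexyl)-3-[3,5-bis(trifluoromethyl)phenyl]thiourea (20 mol %, enantiomer chosen for the drawn configuration), PhCO2H (20 mol %), toluene, 0 °C → rt; then 1 M HCl, THF, 0 °C
Reagents that add atoms: none
Why: Proposed new method: the primary amine condenses with 8 to the cross-conjugated 2-aminodiene, whose C(CH3)2 terminus adds to the thiourea-bound nitroalkene (C6–C5 bond, quaternary C6, catalyst-controlled 5S centre), and the resulting nitronate, acting as the acyl-anion equivalent of the C4 carbonyl, closes onto the vinyl iminium (C4–C3 bond, formal [4+2] double Michael annulation, nitro group equatorial and trans to the chain), after which acid frees the ketone and the tertiary alcohol; the closest known reactions are amine-catalysed formal Diels–Alder reactions of enones with nitroalkenes through 2-aminodienes and primary amine–thiourea additions of isobutyraldehyde to nitroalkenes.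

Step 5
Reactants: 10 (3S,4S)-3-[(3R)-3-hydroxy-3-methylpent-4-en-1-yl]-2,2-dimethyl-4-nitrocyclohexan-1-one
Product: 11 (1R,3S,4S)-3-[(3R)-3-hydroxy-3-methylpent-4-en-1-yl]-2,2-dimethyl-4-nitrocyclohexan-1-ol
Conditions: LiBH(s-Bu)3 (3.2 equiv), THF, −78 → −40 °C; then H2O
Reagents that add atoms: none
Why: Bulky-hydride reduction; the chair is locked by the equatorial nitro group and side chain, the hydride enters C1 from the equatorial side and gives the axial 1R alcohol trans to the C5 chain (as with 4,4-dimethyl-3-keto terpenoids), while the nitro group is only deprotonated and returns on quench; reducing before the basic step 6 also removes the ketone that could allow retro-Michael opening.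

Step 6
Reactants: 11 (1R,3S,4S)-3-[(3R)-3-hydroxy-3-methylpent-4-en-1-yl]-2,2-dimethyl-4-nitrocyclohexan-1-ol
Product: 13 (2S,4R)-4-hydroxy-2-[(3R)-3-hydroxy-3-methylpent-4-en-1-yl]-3,3-dimethylcyclohexan-1-one, via sodium nitronate 12 (not isolated)
Conditions: NaOMe (1.2 equiv), MeOH, 0 °C; then TiCl3 (4 equiv), NH4OAc buffer (pH 5–6), H2O–MeOH, 0 °C → rt
Reagents that add atoms: water, O
Why: Nef reaction in the McMurry form; trivalent titanium reduces the nitronate to the imine, which hydrolyses to the C4 ketone and completes the 1,4-dioxygen pattern; the buffered medium leaves the C5 centre alpha to the new ketone untouched.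

Step 7
Reactants: 13 (2S,4R)-4-hydroxy-2-[(3R)-3-hydroxy-3-methylpent-4-en-1-yl]-3,3-dimethylcyclohexan-1-one
Product: 14 (1R,2S,4R)-2-[(3R)-3-hydroxy-3-methylpent-4-en-1-yl]-1,3,3-trimethylcyclohexane-1,4-diol
Conditions: CeCl3 (anhydrous, 4.5 equiv), CH3MgBr (4.5 equiv), THF, −78 → −40 °C; then H2O
Reagents that add atoms: methylmagnesium bromide, C[Mg]Br
Why: Organocerium 1,2-addition; the axial path to C4 is blocked by the syn-axial C6 methyl, so CH3 enters equatorially and the new hydroxyl is axial and cis to the C5 chain (4R), while CeCl3 suppresses enolisation toward C5.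

Step 8
Reactants: 14 (1R,2S,4R)-2-[(3R)-3-hydroxy-3-methylpent-4-en-1-yl]-1,3,3-trimethylcyclohexane-1,4-diol
Product: 15 (1R,3S,4R)-4-hydroxy-3-[(3R)-3-hydroxy-3-methylpent-4-en-1-yl]-2,2,4-trimethylcyclohexyl acetate
Conditions: Ac2O (1.5 equiv), DMAP (0.2 equiv), pyridine, CH2Cl2, 0 °C → rt
Reagents that add atoms: acetic anhydride, CC(=O)OC(C)=O
Why: DMAP-catalysed acylation takes the only secondary alcohol; the two tertiary alcohols do not react under these conditions.

Step 9
Reactants: 15 (1R,3S,4R)-4-hydroxy-3-[(3R)-3-hydroxy-3-methylpent-4-en-1-yl]-2,2,4-trimethylcyclohexyl acetate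
Product: 17 (1R,3S,4R)-3-[(3R)-3,5-dihydroxy-3-methylpentyl]-4-hydroxy-2,2,4-trimethylcyclohexyl acetate, via alkylborane 16 (not isolated)
Conditions: 9-borabicyclo[3.3.1]nonane (3.5 equiv), THF, 0 °C → rt; then 30% H2O2, aq NaOAc, 0 °C
Reagents that add atoms: hydrogen peroxide, OO
Why: Anti-Markovnikov hydroboration–oxidation of the only alkene gives the primary alcohol; the acetate-buffered peroxide work-up keeps the C1 acetate.

Step 10
Reactants: 17 (1R,3S,4R)-3-[(3R)-3,5-dihydroxy-3-methylpentyl]-4-hydroxy-2,2,4-trimethylcyclohexyl acetate, 18 umbelliferone (7-hydroxycoumarin)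
Product: 19 (1R,3S,4R)-4-hydroxy-3-[(3R)-3-hydroxy-3-methyl-5-(2-oxo-2H-chromen-7-yloxy)pentyl]-2,2,4-trimethylcyclohexyl acetate (CNP0333962.1)
Conditions: PPh3 (1.5 equiv), DIAD (1.5 equiv), THF, 0 °C → rt
Reagents that add atoms: none
Why: Mitsunobu etherification; only the primary alcohol is activated and the acidic phenol (pKa about 7.8) displaces it, leaving the tertiary alcohols and all stereocentres untouched.

**Compound list**

1 | (R)-linalool, (3R)-3,7-dimethylocta-1,6-dien-3-ol | CC(C)=CCC[C@@](C)(O)C=C | starting material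
2 | (3R)-3,7-dimethyl-3-(trimethylsilyloxy)octa-1,6-diene | CC(C)=CCC[C@@](C)(O[Si](C)(C)C)C=C | intermediate
3 | ozonide (1,2,4-trioxolane) of 2 at the trisubstituted alkene | CC1(C)OOC(CC[C@@](C)(O[Si](C)(C)C)C=C)O1 | intermediate
4 | (4R)-4-methyl-4-(trimethylsilyloxy)hex-5-enal | O=CCC[C@@](C)(O[Si](C)(C)C)C=C | intermediate
5 | (5R)-5-methyl-1-nitro-5-(trimethylsilyloxy)hept-6-en-2-ol (both carbinol epimers) | [O-][N+](=O)CC(O)CC[C@@](C)(O[Si](C)(C)C)C=C | intermediate
6 | methanesulfonate of 5 | CS(=O)(=O)OC(C[N+](=O)[O-])CC[C@@](C)(O[Si](C)(C)C)C=C | intermediate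
7 | trimethyl{[(3R,6E)-3-methyl-7-nitrohepta-1,6-dien-3-yl]oxy}silane | [O-][N+](=O)/C=C/CC[C@@](C)(O[Si](C)(C)C)C=C | intermediate
8 | 4-methylpent-1-en-3-one (isopropyl vinyl ketone) | CC(C)C(=O)C=C | starting material
9 | (3S,4S)-2,2-dimethyl-3-[(3R)-3-methyl-3-(trimethylsilyloxy)pent-4-en-1-yl]-4-nitrocyclohexan-1-one | O=C1CC[C@H]([N+](=O)[O-])[C@@H](CC[C@@](C)(O[Si](C)(C)C)C=C)C1(C)C | intermediate
10 | (3S,4S)-3-[(3R)-3-hydroxy-3-methylpent-4-en-1-yl]-2,2-dimethyl-4-nitrocyclohexan-1-one | O=C1CC[C@H]([N+](=O)[O-])[C@@H](CC[C@@](C)(O)C=C)C1(C)C | intermediate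
11 | (1R,3S,4S)-3-[(3R)-3-hydroxy-3-methylpent-4-en-1-yl]-2,2-dimethyl-4-nitrocyclohexan-1-ol | O[C@@H]1CC[C@H]([N+](=O)[O-])[C@@H](CC[C@@](C)(O)C=C)C1(C)C | intermediate
12 | sodium nitronate of 11 | [Na+].O[C@@H]1CCC(=[N+]([O-])[O-])[C@@H](CC[C@@](C)(O)C=C)C1(C)C | intermediate
13 | (2S,4R)-4-hydroxy-2-[(3R)-3-hydroxy-3-methylpent-4-en-1-yl]-3,3-dimethylcyclohexan-1-one | O[C@@H]1CCC(=O)[C@@H](CC[C@@](C)(O)C=C)C1(C)C | intermediate
14 | (1R,2S,4R)-2-[(3R)-3-hydroxy-3-methylpent-4-en-1-yl]-1,3,3-trimethylcyclohexane-1,4-diol | O[C@@H]1CC[C@@](C)(O)[C@@H](CC[C@@](C)(O)C=C)C1(C)C | intermediate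
15 | (1R,3S,4R)-4-hydroxy-3-[(3R)-3-hydroxy-3-methylpent-4-en-1-yl]-2,2,4-trimethylcyclohexyl acetate | CC(=O)O[C@@H]1CC[C@@](C)(O)[C@@H](CC[C@@](C)(O)C=C)C1(C)C | intermediate
16 | B-alkyl-9-borabicyclo[3.3.1]nonane adduct of 15 (boron on the terminal carbon) | CC(=O)O[C@@H]1CC[C@@](C)(O)[C@@H](CC[C@@](C)(O)CCB2C3CCCC2CCC3)C1(C)C | intermediate
17 | (1R,3S,4R)-3-[(3R)-3,5-dihydroxy-3-methylpentyl]-4-hydroxy-2,2,4-trimethylcyclohexyl acetate | CC(=O)O[C@@H]1CC[C@@](C)(O)[C@@H](CC[C@@](C)(O)CCO)C1(C)C | intermediate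
18 | umbelliferone (7-hydroxycoumarin) | O=c1ccc2ccc(O)cc2o1 | starting material
19 | (1R,3S,4R)-4-hydroxy-3-[(3R)-3-hydroxy-3-methyl-5-(2-oxo-2H-chromen-7-yloxy)pentyl]-2,2,4-trimethylcyclohexyl acetate | CC(=O)O[C@@H]1CC[C@@](C)(O)[C@@H](CC[C@@](C)(O)CCOc2ccc3ccc(=O)oc3c2)C1(C)C | target

**Step count and risks**

Total steps: 10. Longest linear sequence: 10 steps, from (R)-linalool 1.

The three steps most likely to fail:

- **Step 4 (annulation).** The hindered aminodiene may form slowly, the vinyl ketone may oligomerise, or the ring may not close. The fallback sets out from 7 and comes back at 9. The catalyst 1-[(1S,2S)-2-aminocyclohexyl]-3-[3,5-bis(trifluoromethyl)phenyl]thiourea adds isobutyraldehyde to 7 (a known reaction type) and gives (3S,6R)-2,2,6-trimethyl-3-(nitromethyl)-6-(trimethylsilyloxy)oct-7-enal F1. CH2=CHMgBr with CeCl3 (2.2 equiv, −78 °C, the nitro group sitting as its nitronate) adds to the aldehyde and gives (5S,8R)-4,4,8-trimethyl-5-(nitromethyl)-8-(trimethylsilyloxy)deca-1,9-dien-3-ol F2. Dess–Martin periodinane gives (5S,8R)-4,4,8-trimethyl-5-(nitromethyl)-8-(trimethylsilyloxy)deca-1,9-dien-3-one F3. DBU then closes F3 by intramolecular nitro-Michael addition to 9, and the acid treatment of step 4 gives 10.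
- **Step 5 (reduction beside a nitro group).** The hydride may attack the nitro group or give the wrong face. The fallback sets out from 10 and comes back at 14. The Nef conditions of step 6, kept cold, are applied to 10 and give (3S)-3-[(3R)-3-hydroxy-3-methylpent-4-en-1-yl]-2,2-dimethylcyclohexane-1,4-dione F4. CH3MgBr with CeCl3 at −78 °C adds to the less hindered C4 ketone (the C1 carbonyl is neopentylic) and gives (3S,4R)-4-hydroxy-3-[(3R)-3-hydroxy-3-methylpent-4-en-1-yl]-2,2,4-trimethylcyclohexan-1-one F5. LiBH(s-Bu)3 then reduces C1 to the axial alcohol, which is 14.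
- **Step 7 (methyl addition).** Enolisation toward C5 or a masked ketone (transannular hemiketal alkoxide) may stop the addition. The fallback sets out from 13 and comes back at 14. Trimethylsulfoxonium iodide with NaH in DMSO transfers CH2 from the equatorial side and gives (3R,4S,6R)-4-[(3R)-3-hydroxy-3-methylpent-4-en-1-yl]-5,5-dimethyl-1-oxaspiro[2.5]octan-6-ol F6. LiAlH4 opens the epoxide at its CH2 carbon and gives 14 with the same C4 configuration.

**Further compounds**

F1 | step 4 | (3S,6R)-2,2,6-trimethyl-3-(nitromethyl)-6-(trimethylsilyloxy)oct-7-enal | O=CC(C)(C)[C@@H](C[N+](=O)[O-])CC[C@@](C)(O[Si](C)(C)C)C=C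
F2 | step 4 | (5S,8R)-4,4,8-trimethyl-5-(nitromethyl)-8-(trimethylsilyloxy)deca-1,9-dien-3-ol | C=CC(O)C(C)(C)[C@@H](C[N+](=O)[O-])CC[C@@](C)(O[Si](C)(C)C)C=C
F3 | step 4 | (5S,8R)-4,4,8-trimethyl-5-(nitromethyl)-8-(trimethylsilyloxy)deca-1,9-dien-3-one | C=CC(=O)C(C)(C)[C@@H](C[N+](=O)[O-])CC[C@@](C)(O[Si](C)(C)C)C=C
F4 | step 5 | (3S)-3-[(3R)-3-hydroxy-3-methylpent-4-en-1-yl]-2,2-dimethylcyclohexane-1,4-dione | O=C1CCC(=O)[C@@H](CC[C@@](C)(O)C=C)C1(C)C
F5 | step 5 | (3S,4R)-4-hydroxy-3-[(3R)-3-hydroxy-3-methylpent-4-en-1-yl]-2,2,4-trimethylcyclohexan-1-one | O=C1CC[C@@](C)(O)[C@@H](CC[C@@](C)(O)C=C)C1(C)C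
F6 | step 7 | (3R,4S,6R)-4-[(3R)-3-hydroxy-3-methylpent-4-en-1-yl]-5,5-dimethyl-1-oxaspiro[2.5]octan-6-ol | O[C@@H]1CC[C@]2(CO2)[C@@H](CC[C@@](C)(O)C=C)C1(C)C
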